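**Remarks on the chemistry**

- Locants: C1–C9 are the bicyclo[3.3.1]nonane core (C1 benzoylated bridgehead, C2/C4/C9 carbonyls, C3 and C5 prenylated, C7 methine, C8 gem-dimethyl). C1'–C3' are the C7 arm that becomes the two-carbon bridge and its CMe2 group. C1''–C3'' are the C3 prenyl group. In adamantane 11 the bridge carbon between C3 and C7 is C10. "Endo" at C7 means the face of ring B turned toward C3.
- Structures 16, 17 and 18 were compared centre by centre. C1, C3, C5 and C7 describe one feasible cage, C2' carries C3' gauche to C4 and anti to C2, H–C2'' is cis to H–C2' across the dioxepane, and all three structures agree, so they are used as drawn.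
- The enol aldehyde 10 and the cage aldol 11 are ring–chain isomers. The neutral material rests as 11, whereas strong base turns the alkoxide of 11 into the ring-opened β-diketonate anion. 10 therefore occurs as a compound only in the acidic quench of step 6. In step 7 the opened species is an anion that the ylide consumes before any protonation.
- Assumption: the cinchonidine-derived catalyst of step 6 is taken to give the antipode drawn for 11. If the sense of induction is opposite, the cinchonine-derived pseudo-enantiomer replaces it and nothing else changes.

## Structural features

The target is a caged polyprenylated acylphloroglucinol in which ring A (C1–C2–C3–C4–C5–C9, ketones at C2, C4 and C9) and ring B (C1–C8–C7–C6–C5–C9) form a bicyclo[3.3.1]nonanetrione that the bridge C7–C1'–C2'–C3 turns into a homoadamantane. C1 carries the benzoyl group next to the gem-dimethyl carbon C8 (type A pattern) and C5 a prenyl group, so C1, C3 and C5 are quaternary and ring A is a non-enolisable β-triketone. A seven-membered 1,2-dioxepane (C2'–C3'–O–O–C2''–C1''–C3) is fused to the cage at C3–C2', and C2'' bears the C3''(CH3)2OOH group. C1, C3, C5 and C7 are locked together by the cage and only need the right absolute sense, whereas C2' (next to C3, with C3' on the C4/C6 flank) and C2'' (its hydrogen cis to H–C2' across the dioxepane) need diastereocontrol. The fragile groups are the ring peroxide with its C2''–H (base-induced Kornblum–DeLaMare cleavage), the tertiary hydroperoxide (reduction, acid), the triketone and benzoyl group (retro-Claisen with alkoxide) and the C5 prenyl alkene. The real difficulty is threefold: the crowded type A core with the C1–C8 bond between two quaternary carbons, the absolute configuration, and the late entry of four oxygen atoms at one of three alkenes. The key step uses the fact that the cage holds the 1,1-disubstituted isopropenyl group on C2' gauche to the prenyl group on C3, so a peroxyl radical on C3' finds C2'' within reach, flanked by the quaternary carbons C3 and C3'.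

## Logic of the disconnections

**18 ⇒ 17.** The O–H of the hydroperoxide is replaced by O–Si. This is the form in which a silane-driven cobalt peroxidation releases a hydroperoxide, so no separate protection is spent. The forward step must cleave Si–O without base, nucleophile or reductant.

**17 ⇒ 16.** The bonds C3'–O, O–C2'' and C3''–O are cut together. All four peroxide oxygens, the dioxepane ring and the C2'' stereocentre disappear, leaving a hydrocarbon-decorated cage with an isopropenyl group on C2' and a prenyl group on C3. The forward step must start at the isopropenyl alkene only, let dioxygen capture outrun carbon–carbon cyclisation, close a seven-membered ring through a peroxyl radical on one face of C2'', and end with a second dioxygen capture.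

**16 ⇒ 15.** The C3–C2' bond is cut. The two-carbon bridge opens, C3 and C2' cease to be stereocentres, and a bicyclic enolised β-diketone with an endo C7 arm remains. The allylic electrophile is carried as a free secondary isopropenyl carbinol and not as a primary carbonate: it is one addition away from an aldehyde, it need not be acylated in the presence of the enol, and the enol itself assists ionisation. The forward step demands C-attack at the internal allyl terminus, formation of a quaternary carbon, and the right face at C2'.

**15 ⇒ 13 + 14.** The C2'–C3' bond is cut, which separates the three-carbon isopropenyl unit from the C7 arm. The forward addition must respect the enolised diketone and two hindered ketones; the carbinol configuration is of no consequence.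

**13 ⇒ 11.** The C1'–C2' bond is cut (one-carbon homologation) and C1' is reconnected to C3 as the aldol carbon C10. This exchanges a reactive, epimerisable formyl compound for 11, a crystallisable cage that base reopens when needed. The forward step must cleave C3–C10 by retro-aldol under the basic ylide, olefinate the anion so formed before C7 epimerises, and hydrolyse 12 without C3 interfering.

**11 ⇒ 5 + 9.** The bonds C5–C6, C1–C8 and C3–C10 are cut. All of ring B comes from 9 in one operation, 10 is the ring-open stage that closes on acidification, and the absolute configuration is set here. The forward step needs enantiofacial control by a chiral cation and a conjugate addition that joins two quaternary carbons.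

**9 ⇒ 8 ⇒ 7 ⇒ 6.** Only oxidation level and a protecting acetate change; the carbon skeleton of 9 is that of 6.

**5 ⇒ 3 + 4, and 3 ⇒ 1 + 2.** Two C-prenylations and one C-acylation of the arene are undone, which leaves 1, 2 and 4.

## Other disconnections considered

Alternative 1: The cut removes C5–C6, C1–C8 and C3–C2' at once. In the forward sense the polyanion of 5 would meet the epoxy enone A2 in one flask: allylic substitution at C6, conjugate addition of C1 to C8, and epoxide opening at C2' by C3, giving the keto carbinol cage A1.
- In its favour: two rings and three carbon–carbon bonds form in a single operation from the same 5, and the epoxide centre of A2 would fix C2' by inversion.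
- Against it here: A1 carries a C1' ketone that must be removed in the presence of four other carbonyl groups. Its tertiary C3' carbinol is β to that ketone and therefore retro-aldol-prone, and it must still be turned into the isopropenyl group of 16. The conjugate addition has to occur at a fully substituted carbon of a cross-conjugated enone, the epoxy ketone is base-labile, and the sense of the cage relative to the epoxide centre rests on one C5 alkylation.
- Comparison: in structure it delivers more than step 6. In mechanism it chains three polar events, each with an O- versus C-alkylation choice, where the chosen plan separates them. In step economy the cage in one step is better than steps 6 to 9 of the chosen plan, and this is the point on which it is superior. The three or more operations needed to adjust C1' and C3' cancel the gain.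

Alternative 2: The cut is the C1'=C2' bond of the enone A3. In the forward sense the keto aldehyde A4 (C3 quaternary with acetonyl endo and prenyl exo, endo formyl on C7) would close by intramolecular aldol condensation.
- In its favour: a classical, metal-free, thermodynamically driven closure. C3–C2' already exists, so no O- versus C-allylation question arises.
- Against it here: A4 needs a stereodefined quaternary C3 built by alkylating a hindered bicyclic diketone next to a formyl group that itself wants to aldolise with C3. The condensation must enolise the neopentyl-type CH2 and not the methyl group, and the base meets a non-enolisable triketone (retro-Claisen). A3 then needs conjugate reduction and methylenation of a hindered methyl ketone to reach 16.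
- Comparison: in structure it reaches the same cage with the wrong oxidation pattern at C1'–C3'. In mechanism it is at least as predictable as the allylpalladium closure. C2' would be set α to a ketone and could be equilibrated, which is better than the kinetic control of step 9. In step economy it is longer by about three steps.

Alternative 3: The cut is C1–C8. In the forward sense acid would protonate the isopropenyl group of the bicyclo[4.3.1]decane A6, and the enolised tricarbonyl carbon C1 would trap the C8 cation to give the acetate cage A5.
- In its favour: the most congested bond, between two quaternary carbons with one bearing the benzoyl group, is made last and intramolecularly with assured Markovnikov regiochemistry. C2' and the C3' oxygen are in place before the cage closes, so the C2' question of step 9 does not arise; on that point it is better than the chosen plan.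
- Against it here: A6 contains a seven-membered carbocycle bridging C3 and C5 with two stereocentres and has no short access. Protonation has no intrinsic preference for the isopropenyl group over the two prenyl groups, the tertiary acetate can ionise, and the tricarbonyl enol tends to react at oxygen. A5 must still lose acetate regioselectively to give 16.
- Comparison: in structure it attacks a bond the chosen plan makes early under base. In mechanism a cation discriminates the three alkenes less well than hydrogen-atom transfer. In step economy it is clearly longer. It is equal to the chosen plan in leaving the final peroxidation unchanged.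

Key step: step 10

## Route

Step 1
Reactants: 1 phloroglucinol; 2 benzoyl chloride
Product: 3 2,4,6-trihydroxybenzophenone
Conditions: AlCl3 (4 equiv), PhNO2, 25 to 80 °C; then ice/aq. HCl
Reagents that add atoms: none
Why: Friedel–Crafts C-acylation of the electron-rich arene; the aluminium-chelated aryl ketone resists a second acylation and any O-benzoate rearranges (Fries) under the same conditions.

Step 2
Reactants: 3 2,4,6-trihydroxybenzophenone; 4 prenyl bromide
Product: 5 clusiaphenone B
Conditions: 4 (2.1 equiv), 10% aq. KOH, 0 °C
Reagents that add atoms: none
Why: C-alkylation of the phloroglucinol phenoxide in water, where solvation of oxygen directs the allylic bromide to the two free ring carbons; mono- and triprenylated material is removed by chromatography.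

Step 3
Reactants: 6 diethyl isopropylidenemalonate
Product: 7 2-(propan-2-ylidene)propane-1,3-diol
Conditions: i-Bu2AlH (4.5 equiv), CH2Cl2, −78 to 0 °C; aq. KNaC4H4O6 (potassium sodium tartrate) work-up
Reagents that add atoms: none
Why: 1,2-Reduction of both ester groups by the electrophilic aluminium hydride, which leaves the tetrasubstituted alkene untouched.

Step 4
Reactants: 7 2-(propan-2-ylidene)propane-1,3-diol
Product: 8 2-(hydroxymethyl)-3-methylbut-2-en-1-yl acetate
Conditions: Ac2O (0.9 equiv), Et3N, DMAP (cat.), CH2Cl2, −20 °C; recovered 7 recycled
Reagents that add atoms: acetic anhydride CC(=O)OC(C)=O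
Why: Monoacylation of a symmetrical diol with a deficit of anhydride; diol, monoacetate and diacetate are easily separated.

Step 5
Reactants: 8 2-(hydroxymethyl)-3-methylbut-2-en-1-yl acetate
Product: 9 2-formyl-3-methylbut-2-en-1-yl acetate
Conditions: TEMPO (10 mol %), PhI(OAc)2 (1.1 equiv), CH2Cl2, 23 °C
Reagents that add atoms: none
Why: Oxoammonium oxidation of the primary allylic alcohol stops at the enal and does not disturb the allylic acetate.

Step 6
Reactants: 5 clusiaphenone B; 9 2-formyl-3-methylbut-2-en-1-yl acetate
Product: 11 adamantane alcohol, via bicyclic aldehyde 10 (not isolated)
Conditions: naphthalene-2,7-diylbis(methylene)-bridged bis(O-allylhydrocinchonidinium) dibromide (20 mol %), CsOH·H2O, 4 Å MS, CH2Cl2, −50 °C; then aq. HCl; recrystallisation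
Reagents that add atoms: none
Why: Alkylative dearomatisation–annulation under chiral phase-transfer catalysis: C5 is alkylated by the acetoxymethyl carbon (C6), C1 adds in conjugate fashion to the CMe2 terminus (C8), acidification releases the enol aldehyde 10, and its C3 enol closes onto the endo formyl group (aldol) to the cage. The first C–C bond formation in the chiral ion pair sets the absolute sense at C5; C1 and C7 follow because only the endo C7 epimer can close, and the C10 carbinol configuration is irrelevant.

Step 7
Reactants: 11 adamantane alcohol
Product: 13 homologated aldehyde, via enol ether 12 (not isolated)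
Conditions: MeOCH2PPh3Cl (5 equiv), KN(SiMe3)2 (4.8 equiv), THF, 0 to 23 °C; then 2 M aq. HCl, THF, 23 °C
Reagents that add atoms: (methoxymethyl)triphenylphosphonium chloride COC[P+](c1ccccc1)(c1ccccc1)c1ccccc1.[Cl-]; water O
Why: Base-induced retro-aldol ring opening coupled to Wittig methoxymethylenation: the C10 hydroxyl is deprotonated, the alkoxide cleaves the C3–C10 bond to a ring-opened potassium β-diketonate carrying a free endo formyl group, excess ylide olefinates this anion as it forms, and acidification gives the neutral enol ether 12, which aqueous acid hydrolyses in the same flask to 13. The diketonate charge shields C2/C4, the C9 and benzoyl ketones are too hindered for the ylide, and C7 is no longer epimerisable once olefinated; any reversible aldol or hemiacetal closure of 13 is undone by the base of step 8.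

Step 8
Reactants: 13 homologated aldehyde; 14 isopropenylmagnesium bromide
Product: 15 allylic alcohol (both C2' carbinol epimers)
Conditions: CeCl3 (4 equiv), 14 (4 equiv), THF, −78 to 0 °C; aq. NH4Cl
Reagents that add atoms: none
Why: Organocerium 1,2-addition: the first equivalent turns the enol into its enolate, which shields C2 and C4, and the weakly basic cerium reagent adds to the unhindered aldehyde in preference to the flanked C9 and benzoyl ketones. The new carbinol centre needs no control because step 9 erases it.

Step 9
Reactants: 15 allylic alcohol
Product: 16 isopropenyl homoadamantane trione
Conditions: Pd(PPh3)4 (10 mol %, zerovalent palladium), 4 Å MS, THF, 60 °C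
Reagents that add atoms: none
Why: Dehydrative intramolecular Tsuji–Trost allylic alkylation: the acidic enol assists ionisation of the allylic alcohol to the 2-methylallyl palladium complex spanning C2'–C3'–C4', and C3 attacks the internal terminus C2' because only that closure gives a seven-membered ring; O-allylation is reversible under the catalyst and drains to the C–C product. Both carbinol epimers converge through the same complex (face exchange via the CH2 terminus); C2' is set by substrate control with the allyl unit on the C4/C6 flank, away from the C8 methyl groups and the C1 benzoyl group, and C3 can only form with its prenyl group exo.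

Step 10
Reactants: 16 isopropenyl homoadamantane trione
Product: 17 triethylsilyl peroxide of the target
Conditions: Co(acac)2 (10 mol %, divalent cobalt), Et3SiH (2.5 equiv), O2 (1 atm, saturated), ClCH2CH2Cl (0.02 M), 23 °C
Reagents that add atoms: triethylsilane CC[SiH](CC)CC; dioxygen O=O
Why: A cobalt hydride formed from Co(acac)2, silane and O2 transfers a hydrogen atom to the CH2 terminus of the isopropenyl group, and the tertiary C3' radical captures O2 to give a peroxyl radical. This radical adds to C2'' of the C3 prenyl group, the resulting tertiary C3'' radical captures a second O2, and the cobalt-bound peroxide is released by the silane as the triethylsilyl peroxide. The closest known reaction type is the Mukaiyama–Isayama silylperoxidation of dienes in which the peroxyl radical cyclises onto the second alkene to give 1,2-dioxolanes and 1,2-dioxanes; the ring here is one atom larger. The dioxepane closes by 7-exo-trig radical addition, helped by the cage-fixed gauche relation of C1'' and C3' about C3–C2' and by the quaternary carbons C3 and C3'. The new stereocentre C2'' is under substrate control: the alkene should be attacked on the face that places its CMe2 terminus on the C4 flank, away from the C2 carbonyl and the benzoyl group, which gives H–C2'' cis to H–C2'. Initiation at the 1,1-disubstituted alkene and not at the two trisubstituted prenyl alkenes rests on the intrinsic preference of hydrogen-atom transfer and on limiting the silane. O2 capture by the C3' radical must outrun its 5-exo addition to C2'', which O2 saturation secures, and the peroxyl closure must outrun reduction by cobalt, which low catalyst loading and high dilution favour. The non-enolisable trione and the benzoyl group are inert under these neutral conditions.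

Step 11
Reactants: 17 triethylsilyl peroxide of the target
Product: 18 CNP0215795.1 (target)
Conditions: Bu4NF, AcOH (1:1, 1.5 equiv), THF, 0 °C
Reagents that add atoms: none
Why: Fluoride-induced Si–O cleavage of the silyl peroxide under acetic acid buffering; without free base there is no Kornblum–DeLaMare cleavage at C2''–H and no retro-Claisen opening of the triketone, and no reductant is present that could break the O–O bonds.

## Compound list

1 | phloroglucinol | Oc1cc(O)cc(O)c1 | starting material
2 | benzoyl chloride | O=C(Cl)c1ccccc1 | starting material
3 | 2,4,6-trihydroxybenzophenone | O=C(c1ccccc1)c1c(O)cc(O)cc1O | intermediate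
4 | prenyl bromide (1-bromo-3-methylbut-2-ene) | CC(C)=CCBr | starting material
5 | clusiaphenone B, 2,4,6-trihydroxy-3,5-bis(3-methylbut-2-en-1-yl)benzophenone | CC(C)=CCc1c(O)c(CC=C(C)C)c(O)c(C(=O)c2ccccc2)c1O | intermediate
6 | diethyl isopropylidenemalonate | CCOC(=O)C(=C(C)C)C(=O)OCC | starting material
7 | 2-(propan-2-ylidene)propane-1,3-diol | CC(C)=C(CO)CO | intermediate
8 | 2-(hydroxymethyl)-3-methylbut-2-en-1-yl acetate | CC(C)=C(CO)COC(C)=O | intermediate
9 | 2-formyl-3-methylbut-2-en-1-yl acetate | CC(C)=C(C=O)COC(C)=O | intermediate
10 | bicyclic aldehyde: 1-benzoyl-4-hydroxy-8,8-dimethyl-3,5-diprenyl-2,9-dioxobicyclo[3.3.1]non-3-ene-7-carbaldehyde, formyl group endo | CC(C)=CC[C@@]12C[C@H](C=O)C(C)(C)[C@@](C(=O)c3ccccc3)(C1=O)C(=O)C(CC=C(C)C)=C2O | intermediate (not isolated)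
11 | adamantane alcohol: 1-benzoyl-10-hydroxy-8,8-dimethyl-3,5-diprenyladamantane-2,4,9-trione, cage configuration as drawn, C10 carbinol centre undefined | CC(C)=CC[C@]12C[C@@H]3C(O)[C@](CC=C(C)C)(C1=O)C(=O)[C@](C(=O)c1ccccc1)(C2=O)C3(C)C | intermediate
12 | enol ether: the 7-(2-methoxyvinyl) analogue of 10, arm endo, E/Z mixture | CC(C)=CC[C@@]12C[C@H](C=COC)C(C)(C)[C@@](C(=O)c3ccccc3)(C1=O)C(=O)C(CC=C(C)C)=C2O | intermediate (not isolated)
13 | homologated aldehyde: the 7-(2-oxoethyl) analogue of 10, arm endo | CC(C)=CC[C@@]12C[C@H](CC=O)C(C)(C)[C@@](C(=O)c3ccccc3)(C1=O)C(=O)C(CC=C(C)C)=C2O | intermediate
14 | isopropenylmagnesium bromide (prop-1-en-2-ylmagnesium bromide) | CC(=C)[Mg]Br | starting material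
15 | allylic alcohol: the 7-(2-hydroxy-3-methylbut-3-en-1-yl) analogue of 10, arm endo, both C2' carbinol epimers | CC(C)=CC[C@@]12C[C@H](CC(O)C(C)=C)C(C)(C)[C@@](C(=O)c3ccccc3)(C1=O)C(=O)C(CC=C(C)C)=C2O | intermediate
16 | isopropenyl homoadamantane trione: C1 benzoyl, C8 gem-dimethyl, C3 and C5 prenyl, C2' isopropenyl on the C4/C6 flank | CC(C)=CC[C@]12C[C@@H]3C[C@H](C(C)=C)[C@](CC=C(C)C)(C1=O)C(=O)[C@](C(=O)c1ccccc1)(C2=O)C3(C)C | intermediate
17 | triethylsilyl peroxide of the target: dioxepane fused at C3–C2', C3''–OOSiEt3 | CC(C)=CC[C@]12C[C@@H]3C[C@@H]4C(C)(C)OO[C@H](C(C)(C)OO[Si](CC)(CC)CC)C[C@@]4(C1=O)C(=O)[C@](C(=O)c1ccccc1)(C2=O)C3(C)C | intermediate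
18 | CNP0215795.1, dioxepane hydroperoxide of the homoadamantane trione | CC(C)=CC[C@]12C[C@@H]3C[C@@H]4C(C)(C)OO[C@H](C(C)(C)OO)C[C@@]4(C1=O)C(=O)[C@](C(=O)c1ccccc1)(C2=O)C3(C)C | target

## Step count and least certain steps

Total: 11 steps. The longest linear sequence is 9 steps (steps 3, 4, 5, then 6 to 11, starting from 6); from 1 the sequence is 8 steps (1, 2, 6 to 11).

**Step 10 (key step).** The most likely failure is that cobalt and silane intercept the C3' peroxyl radical before the slow seven-membered closure, so that peroxidation stops at C3'. Further risks are competing hydrogen-atom transfer to the prenyl alkenes, 5-exo carbon–carbon cyclisation of the C3' radical if the solution is short of O2, and poor facial selectivity at C2''. Fallback, setting out from 16: the same cobalt system run on purpose with more catalyst and silane and at higher concentration should give the uncyclised C3' triethylsilyl peroxide F1. Buffered fluoride as in step 11 frees the C3' hydroperoxide F2. F2 is then cyclised in a metal-free radical chain (di-tert-butyl hyponitrite as initiator, O2, benzene, 30 °C). There the C3' peroxyl radical meets no reductant, closes onto C2'', takes up O2 at C3'' and abstracts the hydroperoxide hydrogen of the next molecule of F2. The product of this chain is the hydroperoxide itself, so the fallback rejoins the route at 18.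

**Step 6.** Enantiofacial control in the first alkylation may be insufficient or of the wrong sense, and the conjugate addition that joins C1 to C8 is sterically the hardest bond of the route. Fallback, setting out from 5 and 9: the annulation is run without chiral catalyst (LiN(SiMe3)2, THF, 0 °C; then aq. HCl) to give 11 together with the mirror-image adamantane alcohol F3. The antipodes are separated by preparative chromatography on an amylose tris(3,5-dimethylphenylcarbamate) phase, and the route is rejoined at 11.

**Step 7.** The basic ylide may epimerise C7 of the ring-opened formyl diketonate before olefination. During hydrolysis the oxocarbenium ion at C2' may be trapped by the C3 enol and not by water, which would lock the cage as a methyl ether. Fallback, setting out from 11: the smaller and faster methylenetriphenylphosphorane (MePPh3Br, KN(SiMe3)2, THF) gives, through the same retro-aldol opening, the C7 vinyl diketone F4. Hydroboration of the monosubstituted alkene with 9-BBN and oxidation with NaBO3·4H2O gives the primary alcohol F5, with no acid used. Oxidation with TEMPO and PhI(OAc)2 rejoins the route at 13.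

**Step 9.** The substrate bias at the allyl terminus may be weak, giving the wrong C2' epimer, and ionisation of the free alcohol may be slow enough for elimination to the diene to compete. Fallback, setting out from 13: Wittig reaction with isopropylidenetriphenylphosphorane (i-PrPPh3I, n-BuLi, THF) gives the C7-endo triprenyl trione F6. Oxidative radical cyclisation with Mn(OAc)3·2H2O (trivalent manganese) and Cu(OAc)2·H2O (divalent copper) in AcOH at 23 °C generates the C3 radical, which can reach only the endo C7 prenyl group; it adds at C2', and the tertiary C3' radical is oxidised by copper to the isopropenyl group. The transition-state geometry differs from that of the palladium closure, and the fallback rejoins the route at 16.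

## Further compounds

F1 | step 10 | uncyclised C3' triethylsilyl peroxide of 16 | CC(C)=CC[C@]12C[C@@H]3C[C@H](C(C)(C)OO[Si](CC)(CC)CC)[C@](CC=C(C)C)(C1=O)C(=O)[C@](C(=O)c1ccccc1)(C2=O)C3(C)C
F2 | step 10 | C3' hydroperoxide of 16 | CC(C)=CC[C@]12C[C@@H]3C[C@H](C(C)(C)OO)[C@](CC=C(C)C)(C1=O)C(=O)[C@](C(=O)c1ccccc1)(C2=O)C3(C)C
F3 | step 6 | mirror-image adamantane alcohol (enantiomer of 11) | CC(C)=CC[C@@]12C[C@H]3C(O)[C@@](CC=C(C)C)(C1=O)C(=O)[C@@](C(=O)c1ccccc1)(C2=O)C3(C)C
F4 | step 7 | C7 vinyl diketone (7-vinyl analogue of 10, endo) | CC(C)=CC[C@@]12C[C@H](C=C)C(C)(C)[C@@](C(=O)c3ccccc3)(C1=O)C(=O)C(CC=C(C)C)=C2O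
F5 | step 7 | primary alcohol (7-(2-hydroxyethyl) analogue of 10, endo) | CC(C)=CC[C@@]12C[C@H](CCO)C(C)(C)[C@@](C(=O)c3ccccc3)(C1=O)C(=O)C(CC=C(C)C)=C2O
F6 | step 9 | C7-endo triprenyl trione (7-prenyl analogue of 10) | CC(C)=CC[C@@]12C[C@H](CC=C(C)C)C(C)(C)[C@@](C(=O)c3ccccc3)(C1=O)C(=O)C(CC=C(C)C)=C2O
A1 | alternative 1 | homoadamantane with C1' ketone and C3' carbinol | CC(C)=CC[C@]12C[C@@H]3C(=O)[C@H](C(C)(C)O)[C@](CC=C(C)C)(C1=O)C(=O)[C@](C(=O)c1ccccc1)(C2=O)C3(C)C
A2 | alternative 1 | acetoxymethyl epoxy enone, 2-[(3,3-dimethyloxiran-2-yl)carbonyl]-3-methylbut-2-en-1-yl acetate, epoxide centre as required for inversion at C2' | CC(C)=C(COC(C)=O)C(=O)[C@@H]1OC1(C)C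
A3 | alternative 2 | homoadamantene methyl enone | CC(C)=CC[C@]12C[C@@H]3C=C(C(C)=O)[C@](CC=C(C)C)(C1=O)C(=O)[C@](C(=O)c1ccccc1)(C2=O)C3(C)C
A4 | alternative 2 | keto aldehyde: C3-acetonyl (endo), C3-prenyl (exo), C7-formyl (endo) bicyclic trione | CC(C)=CC[C@@]12C[C@H](C=O)C(C)(C)[C@@](C(=O)c3ccccc3)(C1=O)C(=O)[C@](CC=C(C)C)(CC(C)=O)C2=O
A5 | alternative 3 | homoadamantane trione with C3' acetate | CC(C)=CC[C@]12C[C@@H]3C[C@H](C(C)(C)OC(C)=O)[C@](CC=C(C)C)(C1=O)C(=O)[C@](C(=O)c1ccccc1)(C2=O)C3(C)C
A6 | alternative 3 | bicyclo[4.3.1]decane triketone (enol form) with C7 isopropenyl and C3' acetate | CC(C)=CC[C@]12C[C@@H](C(C)=C)C[C@H](C(C)(C)OC(C)=O)[C@](CC=C(C)C)(C1=O)C(=O)C(C(=O)c1ccccc1)=C2O
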